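**Retrosynthetic overview**

1. The C3 aryloxymethyl ether is cut at its CH2–O bond (Mitsunobu with eugenol), leading back to the trans C3 hydroxymethyl compound and then to the trans C3 ethyl ester; the C4' phenol is carried as a MOM ether.
2. The trans ester comes from the cis ester by enolate epimerisation at C3, a thermodynamic funnel that leaves C2 untouched.
3. The cis ester comes from an acyclic, achiral aryl diazoacetate by enantioselective dirhodium-catalysed intramolecular C–H insertion. This forms the C2–C3 bond and the dihydrofuran ring, the only ring made in the route; the three benzene rings are bought.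
4. Enabling feature: the O1–CH2–aryl methylene (future C2). Its C–H bonds are activated by the lone pair of O1 and by the electron-rich 4-oxygenated aryl ring, and they sit 1,5 to the carbene carbon (future C3) across the C3a–C7a–O1 edge of ring A.
5. The diazo ester comes from ortho-iodinated eugenol, MOM-protected vanillyl alcohol (Mitsunobu) and ethyl diazoacetate (palladium-catalysed coupling at the iodide).

Key step: step 6

Remark: benzofuran numbering is used (O1, C2, C3, C3a to C7a; ring A is the benzo ring). By analogy with related 2-(benzyloxy)aryl diazoacetates, the R-configured phthaloyl-tert-leucinate catalyst is assumed to deliver the 2S centre; if the sense proves opposite, the mirror-image catalyst Rh2(S-PTTL)4 would be used with nothing else changed.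

**Route**

Step 1
Reactants: 1 eugenol (4-allyl-2-methoxyphenol)
Product: 2 4-allyl-2-iodo-6-methoxyphenol
Conditions: NaI, NaOH, MeOH, 0 °C; aq. NaOCl added dropwise
Reagents that add atoms: sodium iodide, [Na+].[I-]
Why: Electrophilic aromatic iodination of the phenoxide by hypoiodite made in the flask; the para position is blocked by the allyl group, so iodine should enter the only free position ortho to the phenoxide oxygen, and the phenoxide ring should outcompete the isolated terminal alkene.

Step 2
Reactants: 3 vanillin
Product: 4 3-methoxy-4-(methoxymethoxy)benzaldehyde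
Conditions: MOMCl, iPr2NEt, CH2Cl2, 0 °C to rt
Reagents that add atoms: chloromethyl methyl ether (MOMCl), COCCl
Why: O-alkylation of the phenol (Williamson-type acetal ether formation) gives a base-stable, acid-labile protecting group that survives every later step up to the last.

Step 3
Reactants: 4 3-methoxy-4-(methoxymethoxy)benzaldehyde
Product: 5 [3-methoxy-4-(methoxymethoxy)phenyl]methanol
Conditions: NaBH4, MeOH, 0 °C
Reagents that add atoms: none
Why: Borohydride reduction of an aromatic aldehyde to the benzylic alcohol; the MOM ether is inert.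

Step 4
Reactants: 2 4-allyl-2-iodo-6-methoxyphenol; 5 [3-methoxy-4-(methoxymethoxy)phenyl]methanol
Product: 6 5-allyl-1-iodo-3-methoxy-2-{[3-methoxy-4-(methoxymethoxy)benzyl]oxy}benzene
Conditions: PPh3, DIAD, THF, 0 °C to rt
Reagents that add atoms: none
Why: Mitsunobu etherification of an acidic ortho-iodophenol with a primary benzylic alcohol under neutral conditions, which avoids handling a labile 4-alkoxybenzyl halide.

Step 5
Reactants: 6 5-allyl-1-iodo-3-methoxy-2-{[3-methoxy-4-(methoxymethoxy)benzyl]oxy}benzene; 7 ethyl diazoacetate
Product: 8 ethyl 2-diazo-2-[5-allyl-3-methoxy-2-{[3-methoxy-4-(methoxymethoxy)benzyl]oxy}phenyl]acetate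
Conditions: Pd(PPh3)4 (5 mol %), Ag2CO3 (0.5 equiv), Et3N, toluene, rt
Reagents that add atoms: none
Why: Palladium-catalysed cross-coupling of an aryl iodide with the C–H bond of an acceptor diazo compound (oxidative addition to zerovalent palladium, silver-assisted palladation of ethyl diazoacetate, reductive elimination), which keeps the diazo group and runs at room temperature, where the allyl group and the benzylic ether should be inert.

Step 6
Reactants: 8 ethyl 2-diazo-2-[5-allyl-3-methoxy-2-{[3-methoxy-4-(methoxymethoxy)benzyl]oxy}phenyl]acetate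
Product: 9 ethyl (2S,3R)-5-allyl-7-methoxy-2-[3-methoxy-4-(methoxymethoxy)phenyl]-2,3-dihydro-1-benzofuran-3-carboxylate (cis)
Conditions: Rh2(R-PTTL)4 (dirhodium tetrakis[N-phthaloyl-(R)-tert-leucinate], 1 mol %), toluene, −60 °C, slow addition of 8
Reagents that add atoms: none
Why: The catalyst expels N2 from 8 to give an electrophilic donor/acceptor rhodium carbene at the future C3, which inserts through a concerted, asynchronous, hydride-shift-like three-centre transition state into one of the two enantiotopic C–H bonds of the O1–CH2–aryl methylene and so forms the C2–C3 bond. The closest known reaction type is the enantioselective intramolecular 1,5-C–H insertion of 2-(benzyloxy)aryl diazoacetates under dirhodium tetrakis(N-phthaloyl amino-acid carboxylate) catalysis, which favours cis-2-aryl-2,3-dihydrobenzofuran-3-carboxylates. The dihydrofuran ring is closed by 1,5-insertion, the carbene carbon and the C–H carbon being joined across the C3a–C7a–O1 tether into a five-membered ring. C2 is set by the catalyst, whose phthalimido wall should differentiate the two enantiotopic hydrogens (R-catalyst chosen for 2S); C3 is set relative to C2 in the insertion transition state, which is expected to give the cis (3R) ester as the kinetic product, to be corrected in step 7. The step needs chemoselectivity for this C–H bond over intermolecular cyclopropanation of the allyl group, aromatic cycloaddition and carbene dimerisation. The double activation of the C–H bond by O1 and by the electron-rich 3-methoxy-4-(methoxymethoxy)phenyl ring, the meta position of the allyl group (out of intramolecular reach), slow addition and low temperature should secure it.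

Step 7
Reactants: 9 ethyl (2S,3R)-5-allyl-7-methoxy-2-[3-methoxy-4-(methoxymethoxy)phenyl]-2,3-dihydro-1-benzofuran-3-carboxylate (cis)
Product: 10 ethyl (2S,3S)-5-allyl-7-methoxy-2-[3-methoxy-4-(methoxymethoxy)phenyl]-2,3-dihydro-1-benzofuran-3-carboxylate (trans)
Conditions: NaOEt (0.3 equiv), EtOH, rt
Reagents that add atoms: none
Why: Base-mediated epimerisation through the C3 ester enolate under thermodynamic control should place the ester and the C2 aryl group on opposite faces; C2 carries no acidic hydrogen and keeps its configuration, so any trans ester formed directly in step 6 converges on the same product.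

Step 8
Reactants: 10 ethyl (2S,3S)-5-allyl-7-methoxy-2-[3-methoxy-4-(methoxymethoxy)phenyl]-2,3-dihydro-1-benzofuran-3-carboxylate (trans)
Product: 11 [(2S,3R)-5-allyl-7-methoxy-2-[3-methoxy-4-(methoxymethoxy)phenyl]-2,3-dihydro-1-benzofuran-3-yl]methanol (trans)
Conditions: LiAlH4, THF, 0 °C; Rochelle salt work-up
Reagents that add atoms: none
Why: Hydride reduction of the ester to the primary alcohol; both stereocentres are untouched (the C3 descriptor changes from S to R only through the change in substituent priority), and alkenes, aryl ethers and the MOM ether are inert.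

Step 9
Reactants: 11 [(2S,3R)-5-allyl-7-methoxy-2-[3-methoxy-4-(methoxymethoxy)phenyl]-2,3-dihydro-1-benzofuran-3-yl]methanol; 1 eugenol
Product: 12 (2S,3R)-5-allyl-3-[(4-allyl-2-methoxyphenoxy)methyl]-7-methoxy-2-[3-methoxy-4-(methoxymethoxy)phenyl]-2,3-dihydro-1-benzofuran
Conditions: PPh3, DIAD, THF, 0 °C to rt
Reagents that add atoms: none
Why: Mitsunobu etherification of a primary alcohol with a phenol of suitable acidity; the reaction takes place at the CH2 group, so no stereocentre is involved.

Step 10
Reactants: 12 (2S,3R)-5-allyl-3-[(4-allyl-2-methoxyphenoxy)methyl]-7-methoxy-2-[3-methoxy-4-(methoxymethoxy)phenyl]-2,3-dihydro-1-benzofuran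
Product: 13 4-[(2S,3R)-5-allyl-3-[(4-allyl-2-methoxyphenoxy)methyl]-7-methoxy-2,3-dihydro-1-benzofuran-2-yl]-2-methoxyphenol (CNP0138854.1)
Conditions: HCl (cat.), MeOH/THF, rt to 40 °C
Reagents that add atoms: none
Why: Acid-catalysed acetal exchange with methanol should cleave the aryl MOM ether under conditions mild enough for the allyl groups, the methyl ethers and the aryl alkyl ether; C3 is not affected, and the trans ring fusion is the thermodynamic arrangement should the benzylic C2–O1 bond ionise reversibly.

**Compound list**

1 | eugenol (4-allyl-2-methoxyphenol) | C=CCc1ccc(O)c(OC)c1 | starting material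
2 | 4-allyl-2-iodo-6-methoxyphenol | C=CCc1cc(I)c(O)c(OC)c1 | intermediate
3 | vanillin | COc1cc(C=O)ccc1O | starting material
4 | 3-methoxy-4-(methoxymethoxy)benzaldehyde | COCOc1ccc(C=O)cc1OC | intermediate
5 | [3-methoxy-4-(methoxymethoxy)phenyl]methanol | COCOc1ccc(CO)cc1OC | intermediate
6 | 5-allyl-1-iodo-3-methoxy-2-{[3-methoxy-4-(methoxymethoxy)benzyl]oxy}benzene | C=CCc1cc(I)c(OCc2ccc(OCOC)c(OC)c2)c(OC)c1 | intermediate
7 | ethyl diazoacetate | CCOC(=O)C=[N+]=[N-] | starting material
8 | ethyl 2-diazo-2-[5-allyl-3-methoxy-2-{[3-methoxy-4-(methoxymethoxy)benzyl]oxy}phenyl]acetate | CCOC(=O)C(=[N+]=[N-])c1cc(CC=C)cc(OC)c1OCc1ccc(OCOC)c(OC)c1 | intermediate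
9 | ethyl (2S,3R)-5-allyl-7-methoxy-2-[3-methoxy-4-(methoxymethoxy)phenyl]-2,3-dihydro-1-benzofuran-3-carboxylate (cis) | CCOC(=O)[C@@H]1c2cc(CC=C)cc(OC)c2O[C@@H]1c3ccc(OCOC)c(OC)c3 | intermediate
10 | ethyl (2S,3S)-5-allyl-7-methoxy-2-[3-methoxy-4-(methoxymethoxy)phenyl]-2,3-dihydro-1-benzofuran-3-carboxylate (trans) | CCOC(=O)[C@H]1c2cc(CC=C)cc(OC)c2O[C@@H]1c3ccc(OCOC)c(OC)c3 | intermediate
11 | [(2S,3R)-5-allyl-7-methoxy-2-[3-methoxy-4-(methoxymethoxy)phenyl]-2,3-dihydro-1-benzofuran-3-yl]methanol (trans) | OC[C@H]1c2cc(CC=C)cc(OC)c2O[C@@H]1c3ccc(OCOC)c(OC)c3 | intermediate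
12 | (2S,3R)-5-allyl-3-[(4-allyl-2-methoxyphenoxy)methyl]-7-methoxy-2-[3-methoxy-4-(methoxymethoxy)phenyl]-2,3-dihydro-1-benzofuran | C=CCc1ccc(OC[C@H]2c3cc(CC=C)cc(OC)c3O[C@@H]2c2ccc(OCOC)c(OC)c2)c(OC)c1 | intermediate
13 | 4-[(2S,3R)-5-allyl-3-[(4-allyl-2-methoxyphenoxy)methyl]-7-methoxy-2,3-dihydro-1-benzofuran-2-yl]-2-methoxyphenol (CNP0138854.1) | C=CCc1ccc(OC[C@H]2c3cc(CC=C)cc(OC)c3O[C@@H]2c2ccc(O)c(OC)c2)c(OC)c1 | target

**Step count**

Total steps: 10. Longest linear sequence: 9 steps (vanillin 3 to target 13, steps 2 to 10).

**Steps most likely to fail, with fallbacks**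

Step 5. Oxidative addition and coupling at the hindered, electron-rich iodide may be slow, so that palladium-mediated loss of N2 from the diazo ester (carbene dimerisation) or Heck-type engagement of the allyl group takes over. The fallback sets out from 6 and builds the arylacetate first. A Reformatsky–Negishi coupling of 6 with BrZnCH2CO2Et (made from ethyl bromoacetate and zinc dust) under Pd2(dba)3/XPhos in THF at 60 °C should give ethyl 2-[5-allyl-3-methoxy-2-{[3-methoxy-4-(methoxymethoxy)benzyl]oxy}phenyl]acetate F1. Regitz diazo transfer to F1 (4-acetamidobenzenesulfonyl azide, DBU, MeCN, 0 °C to rt) then returns to the route at 8.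

Step 6. Discrimination between the two enantiotopic benzylic hydrogens may be incomplete, so that material of insufficient enantiomeric purity is carried forward. The fallback moves the source of enantiopurity from the catalyst to a separation of covalent diastereomers. It sets out from scalemic 11 (steps 6 to 8 run as written). Acylation with (1S)-camphanic chloride (Et3N, DMAP, CH2Cl2) should give the (1S,4R)-camphanate of 11 F2 together with the (1S,4R)-camphanate of the mirror image of 11 F3. These are separated by crystallisation or chromatography, and methanolysis of F2 (K2CO3, MeOH, rt) returns to the route at 11 as a single enantiomer.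

Step 9. The oxyphosphonium intermediate may undergo β-elimination with loss of the benzylic C3 hydrogen (exocyclic alkene, then aromatisation to a benzofuran), or the reduced azodicarboxylate may be alkylated in place of the phenol. The fallback sets out from 11 and separates activation from displacement. MsCl and Et3N in CH2Cl2 at 0 °C should give the methanesulfonate of 11 F4. Williamson displacement with eugenol 1 and Cs2CO3 in DMF at 50 °C, with a weakly basic and highly nucleophilic phenoxide, returns to the route at 12.

**Further compounds**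

F1 | step 5 | ethyl 2-[5-allyl-3-methoxy-2-{[3-methoxy-4-(methoxymethoxy)benzyl]oxy}phenyl]acetate | CCOC(=O)Cc1cc(CC=C)cc(OC)c1OCc1ccc(OCOC)c(OC)c1
F2 | step 6 | [(2S,3R)-5-allyl-7-methoxy-2-[3-methoxy-4-(methoxymethoxy)phenyl]-2,3-dihydro-1-benzofuran-3-yl]methyl (1S,4R)-camphanate | O=C(OC[C@H]1c2cc(CC=C)cc(OC)c2O[C@@H]1c3ccc(OCOC)c(OC)c3)[C@@]45CC[C@@](C)(C(=O)O4)C5(C)C
F3 | step 6 | [(2R,3S)-5-allyl-7-methoxy-2-[3-methoxy-4-(methoxymethoxy)phenyl]-2,3-dihydro-1-benzofuran-3-yl]methyl (1S,4R)-camphanate | O=C(OC[C@@H]1c2cc(CC=C)cc(OC)c2O[C@H]1c3ccc(OCOC)c(OC)c3)[C@@]45CC[C@@](C)(C(=O)O4)C5(C)C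
F4 | step 9 | [(2S,3R)-5-allyl-7-methoxy-2-[3-methoxy-4-(methoxymethoxy)phenyl]-2,3-dihydro-1-benzofuran-3-yl]methyl methanesulfonate | CS(=O)(=O)OC[C@H]1c2cc(CC=C)cc(OC)c2O[C@@H]1c3ccc(OCOC)c(OC)c3
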